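## Structural features

The target is a nine-membered carbocycle (C1–C9) with an (E)-trisubstituted alkene C4=C5 carrying the C4 methyl group and a second, ring-cis alkene C7=C8 that bears a formyl group (an (E)-enal by CIP); C6 is a doubly allylic methylene between them. C9 is an sp3 methine carrying the second formyl group, so C8 and C9 form a 1,4-dialdehyde, and C1 carries an exocyclic methine Cb substituted by CH2OAc (Ca) and a 4-methylpent-3-enyl chain. The three stereocentres are contiguous: Cb (R) outside the ring, C1 (S) and C9 (S) inside it, with the C1 side chain and the C9 formyl group trans on the ring. The fragile points are the C9 hydrogen (α to one aldehyde and allylic to the enal, so easily epimerised or moved into conjugation), the strained (E)-cyclononene (open to transannular carbonyl–ene chemistry under acid) and the base-labile primary acetate. In addition, a free Ca hydroxyl would close onto the C9 formyl carbon as a six-membered lactol. The real difficulty is threefold: closing a nine-membered ring that contains an E alkene, relating the exocyclic centre Cb to C1, and placing the acetate on Ca without ever holding a free hydroxy aldehyde. The key step exploits the six-atom chain acetate O–Ca–Cb–C1–C9–C(formyl). Closed through oxygen it is a 3,4-dihydro-2H-pyran whose enol ether carbon is the C9 formyl carbon, so Cb and C1 can be set as neighbours on a six-membered ring by a [4+2] cycloaddition, and the nucleophilic enol ether position C9 then serves to attach C8.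

## Logic of the disconnections

32 ⇒ 31 ⇒ 30. The acyl C–O bond of the acetate and the two C=O bonds are taken back to a free Ca hydroxyl and two C=N–NMe2 groups. The cut is made here because a free Ca hydroxyl next to a free C9 formyl group would exist as a lactol and be acetylated at the wrong oxygen. With both aldehydes masked, the only hydroxyl of 30 is the one to be acetylated. The gain is that the ester and both aldehydes are absent from all earlier chemistry. The forward demand is an unmasking (31 → 32) that is neither acidic (transannular ene reaction) nor basic (C9).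

30 ⇒ 28 (through 29). The Ca oxygen is re-joined to the C9 formyl carbon and the C9 hydrogen is removed, giving a bicyclic dienol ether. One dihydropyran ring then masks the Ca hydroxyl and the C9 aldehyde together and makes C9 sp2, so no C9 stereocentre has to survive the ring construction. The demand on the forward step is twofold. It must protonate C9 and not C7, which is why the C8 formyl group is installed first and makes C7 electron-poor. It must also leave C9 trans to C1, which is entrusted to equilibration in 29.

28 ⇒ 27 ⇒ 25. The C8–CHO bond is cut, first to a C8–O triflate bond and then to the C8 ketone. In 25 the carbonyl is flanked by sp2 C9 and can enolise only towards C7, and the ring size allows only the ring-cis enol geometry, so regio- and stereochemistry of the enal are settled by the substrate. The formyl carbon then comes from carbon monoxide. The demand is that CO insertion outruns hydride transfer.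

25 ⇒ 24 ⇒ 23. After a phenylsulfonyl group is put back on C7, the ring is opened at C6–C7. C6 is allylic and C7 is α to the C8 carbonyl, so these are the natural electrophile and nucleophile, and the sulfone makes C7 a soft carbanion accessible with carbonate. The precursor 23 is an open chain held on a six-membered ring. The demand is an intramolecular SN2 reaction that beats oligomerisation and does not scramble C4=C5.

23 ⇒ 22 ⇒ 19 + 20, and 19 ⇒ 17. The C7–C8 bond is cut (sulfonyl carbanion plus aldehyde, oxidation level adjusted afterwards), then the C8–C9 bond (formylation of the enol ether β-carbon). C9 is the only nucleophilic carbon of the dihydropyran, and C7 and C8 each come from a one-carbon reagent. The demand is that the carbanion adds to the aldehyde of 19 and leaves its allylic chloride alone.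

17 ⇒ 15 ⇒ 12. C6–Cl goes back to C6–OH, then C5–C6 and C4–CH3 are cut together to the terminal alkyne. This is the carbometalation retron for an (E)-trisubstituted alkene: three carbons and the alkene geometry reduce to one alkyne. The demand is syn addition with methyl on the internal carbon, in the presence of the enol ether.

12 ⇒ 10 (through 11). Ca–H is returned to Ca–OEt and the acetylenic C–H to C–Si, which reveals the cycloadduct. The demand is removal of the acetal oxygen without the side-chain alkene capturing the intermediate cation.

10 ⇒ 4 + 9. The C1–Cb and O–Ca bonds are cut in a retro-[4+2] sense. This removes the ring and three stereocentres at once and leaves two achiral, linear partners. The demand is an endo, face-selective cycloaddition in which the E geometry of 4 and the Z geometry of 9 are translated into the all-cis adduct.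

4 ⇒ 2 + 3 ⇒ 1, and 9 ⇒ 8 ⇒ 5 + 6. The enal C=C bond is cut to an aldehyde and a two-carbon ylide, and 2 is the oxidation product of 1. The enol ether is traced to the alkyne (syn hydrogenation for Z) and this to an acetylide and a primary bromide by cutting the bond between Cb and its side chain. The demands are E selectivity in the olefination, and substitution rather than elimination at the homoallylic bromide.

## Other disconnections considered

Alternative 1: The cut is the ring bond C1–C9, made as a retro-[3,3] shift in which the oxygen of the C9 carboxyl group is re-attached to Cc. This expands the carbocycle into the thirteen-membered allylic lactone A2. Forward, A2 would be enolised and O-silylated (LiN(iPr)2, Me3SiCl) and would contract by an Ireland–Claisen rearrangement to the nine-membered acid A1.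
- In its favour: the ring and a bond between two stereocentres would arise together in one intramolecular pericyclic step. Ring closure is shifted to a macrolactonisation, which is easier than any direct nine-membered closure. C1 would be set by 1,3-transfer from the Cc carbinol centre and C9 kinetically by the cyclic transition state. C9 already carries its one-carbon substituent and C8 its CH2O group.
- Against it here: Cb emerges as an sp2 carbon of the new Cb=Cc alkene, so the Cb centre would have to be made afterwards by face-selective reduction of one trisubstituted alkene among four. The C9 outcome depends on enolate geometry and on a chair or boat arrangement inside a thirteen-membered ring and is hard to predict. The C9 methylene of A2 is both α to the ester and allylic, so the site of enolisation is not assured. A2 itself needs two defined trisubstituted alkenes, the Cb=C1 alkene, the Cc stereocentre and a macrolactonisation.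
- Comparison, structure: A1 is better than the chosen plan for the ring (formed together with C1 and C9) and for C9 (kinetic control, where the chosen plan relies on equilibration). It is worse for Cb, which the chosen plan sets with C1 in one catalytic step.
- Comparison, mechanism: both key steps are concerted pericyclic reactions. The alternative draws its asymmetry from a stoichiometric stereocentre, the chosen plan from a catalyst.
- Comparison, step economy: the endgame from A1 (alkene reduction, acid to aldehyde, two deprotections, acetylation, oxidation) is about as long as steps 13–18. The approach to A2 is expected to be longer than steps 1–12, so the alternative is at best equal overall.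

Alternative 2: The cut is a retrosynthetic bond across the ring between C4 and C9, which turns the cyclononene into the cis-hydrindanol monotosylate A4 (C9 carbinol, C4 angular methyl, C5 tosylate). Forward, A4 would be deprotonated (KOtBu) and would undergo Grob fragmentation to the (E)-cyclononenone A3.
- In its favour: the fragmentation is stereospecific, since the antiperiplanar C4–C9 bond and equatorial tosylate translate directly into the E geometry of C4=C5. No high dilution is needed, and C1 and Cb can be installed on a rigid bicycle. On ring formation this is the better of the two plans; it is more dependable than the intramolecular alkylation of step 12.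
- Against it here: A3 has a ketone at C9 and bare methylenes at C7 and C8. The C9 formyl carbon, the C8 formyl carbon and the C7=C8 unsaturation would all have to be introduced on the strained ring. The ketone is flanked by the C1 methine, so enolate chemistry directed at C8 puts the C1 stereocentre at risk. Three stereocentres of A4 (C4, C5, C9) would be built only to be destroyed.
- Comparison, structure: A3 is further from the target than 25 is (25 lacks one carbon; A3 lacks two carbons and a double bond).
- Comparison, mechanism: heterolytic fragmentation against SN2 ring closure, the fragmentation being the safer.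
- Comparison, step economy: equal or somewhat longer before the key step, clearly longer after it.

Alternative 3: The cut is the ring bond C2–C3 together with retrosynthetic formation of C5–C9, which contracts the carbocycle to the trans-1,2-dialkenylcyclopentenol A6. In A6 the C9 carbinol bears the C1=C2 alkenyl group, C5 bears the C4(CH3)=C3 isopropenyl group, and C7=C8 lies inside the five-membered ring. Forward, A6 would be deprotonated (KH, 18-crown-6) and would undergo an anionic oxy-Cope rearrangement; protonation at C1 would give the dienone A5.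
- In its favour: a four-atom ring expansion without dilution, and E geometry at C4=C5 from a chair-like transition state. The ring-cis C7=C8 bond and its CH2O substituent are carried in from the cyclopentene. On this point the alternative is better than the chosen plan, where the C8 carbon needs triflation and carbonylation. The assembly of A6 is convergent.
- Against it here: C1 would be created by protonation of a medium-ring enolate, controlled only by the exocyclic Cb centre, and would stay α to the ketone. The C9 ketone, flanked by the C1 methine and the substituted C8, still needs a one-carbon homologation to CH–CHO with control of C9. The trans relationship in A6 must be secured in a 1,2-addition next to a stereocentre.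
- Comparison, structure: A5 is closer to the target than 25 at C7/C8 and further at C9; Cb must be made separately in both plans.
- Comparison, mechanism: a [3,3] ring expansion is the equal of the chosen ring closure in reliability. It has two stereochemically open events (C1 protonation, C9 homologation) where the chosen plan has one (C9 equilibration).
- Comparison, step economy: probably equal, possibly one or two steps shorter, at the price of weaker stereocontrol.

Key step: step 5

Assumption: the chromium complex of the (1S,2R)-aminoindanol ligand is taken to deliver the (2S,3R,4R) adduct 10 by analogy with the facial sense of this catalyst class; if the sense is the opposite, the (1R,2S) ligand is used and nothing else changes.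

Remark: 10 was checked atom by atom against 32; all-cis (2S,3R,4R)-10 carries Cb (R) and C1 (S) of the target, and no structure needed correction. The CIP label at C1 changes along the route only because its neighbours change. Compounds 1, 3, 5, 6 and 20 are catalogue chemicals.

## Route

Step 1
Reactants: 1 5-(trimethylsilyl)pent-4-yn-1-ol
Product: 2 5-(trimethylsilyl)pent-4-ynal
Conditions: TEMPO (10 mol%), PhI(OAc)2, CH2Cl2, rt
Reagents that add atoms: none
Why: Nitroxyl-catalysed oxidation of a primary alcohol stops at the aldehyde and does not touch the silylalkyne.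

Step 2
Reactants: 2 5-(trimethylsilyl)pent-4-ynal; 3 (triphenylphosphoranylidene)acetaldehyde
Product: 4 (E)-7-(trimethylsilyl)hept-2-en-6-ynal
Conditions: toluene, 80 °C
Reagents that add atoms: none
Why: Wittig olefination with the formyl-stabilised ylide is E-selective (reversible addition, thermodynamic oxaphosphetane); a small excess of 2 suppresses a second homologation of the product enal.

Step 3
Reactants: 5 ethoxyacetylene; 6 5-bromo-2-methylpent-2-ene
Product: 8 1-ethoxy-6-methylhept-5-en-1-yne, via lithium ethoxyacetylide 7 (not isolated)
Conditions: n-BuLi, THF, −78 °C; then 6, DMPU, −78 °C → rt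
Reagents that add atoms: none
Why: Deprotonation gives the lithium alkynyl ether, and its SN2 alkylation by the primary bromide in a dipolar co-solvent installs the 4-methylpent-3-enyl chain; low temperature limits E2 loss of HBr from the homoallylic bromide.

Step 4
Reactants: 8 1-ethoxy-6-methylhept-5-en-1-yne
Product: 9 (Z)-1-ethoxy-6-methylhepta-1,5-diene
Conditions: H2 (1 atm), Pd/CaCO3 poisoned with Pb(OAc)2 (Lindlar catalyst), quinoline, hexane, 0 °C → rt
Reagents that add atoms: none
Why: Lindlar semihydrogenation delivers both hydrogens to one face of the alkyne and gives the (Z)-enol ether; the trisubstituted alkene is not reduced on the poisoned catalyst.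

Step 5
Reactants: 4 (E)-7-(trimethylsilyl)hept-2-en-6-ynal; 9 (Z)-1-ethoxy-6-methylhepta-1,5-diene
Product: 10 (2S,3R,4R)-2-ethoxy-3-(4-methylpent-3-en-1-yl)-4-[4-(trimethylsilyl)but-3-yn-1-yl]-3,4-dihydro-2H-pyran
Conditions: Cr(L)Cl (10 mol%; L = Schiff base of 3-(1-adamantyl)-5-methylsalicylaldehyde and (1S,2R)-1-aminoindan-2-ol), 4 Å MS, neat, 9 (2 equiv), rt → 40 °C
Reagents that add atoms: none
Why: The trivalent chromium centre binds the aldehyde oxygen of 4 and lowers the LUMO of the 1-oxadiene, which takes up the electron-rich enol ether 9 in a concerted, asynchronous inverse-electron-demand hetero-Diels–Alder reaction in which C1–Cb bonding runs ahead of O–Ca bonding. The closest known reaction type is the chromium-catalysed enantioselective cycloaddition of α,β-unsaturated aldehydes with alkyl vinyl ethers; a β-substituted (Z)-enol ether lies at the limit of that scope. The dihydropyran ring is closed by intermolecular [4+2] cycloaddition of a four-atom (O=C–C=C) and a two-atom (C=C) component through an endo transition state. C4 of 10 (C1 of the target) is set by the enal face that the adamantyl-substituted ligand leaves open. C3 (Cb) follows from suprafacial addition across the (Z)-double bond, which places the side chain cis to ethoxy. C2 (the acetal centre, removed in step 6) follows from the endo orientation of ethoxy. Because the enal is E and the enol ether is Z, endo addition gives the all-cis adduct. The step needs chemoselectivity for the enol ether over the trisubstituted alkene and the alkyne (secured by the much higher HOMO of the enol ether), the regiochemistry that joins nucleophilic Cb to electrophilic C1 (secured by the polarisation of both partners), and endo and facial selectivity (secured by the catalyst).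

Step 6
Reactants: 10 (2S,3R,4R)-2-ethoxy-3-(4-methylpent-3-en-1-yl)-4-[4-(trimethylsilyl)but-3-yn-1-yl]-3,4-dihydro-2H-pyran
Product: 12 (3R,4S)-4-(but-3-yn-1-yl)-3-(4-methylpent-3-en-1-yl)-3,4-dihydro-2H-pyran, via silyl-capped dihydropyran 11 (not isolated)
Conditions: Et3SiH (5 equiv), BF3·OEt2 (1.2 equiv), CH2Cl2, −78 °C; then MeOH, K2CO3, −78 °C → rt
Reagents that add atoms: none
Why: Ionic reduction of the cyclic acetal: BF3 removes ethoxide, the ring oxocarbenium ion takes hydride from the silane, and the basic methanol quench then cleaves the C(sp)–Si bond. The two ring stereocentres are not involved, and the large excess of silane at low temperature is meant to outrun capture of the cation by the side-chain alkene.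

Step 7
Reactants: 12 (3R,4S)-4-(but-3-yn-1-yl)-3-(4-methylpent-3-en-1-yl)-3,4-dihydro-2H-pyran
Product: 15 (2E)-3-methyl-5-[(3R,4S)-3-(4-methylpent-3-en-1-yl)-3,4-dihydro-2H-pyran-4-yl]pent-2-en-1-ol, via alkenyldimethylalane 13 (not isolated), via lithium alkenylalanate 14 (not isolated)
Conditions: Me3Al, Cp2ZrCl2 (25 mol%), CH2Cl2, 0 °C → rt; then n-BuLi, THF, −78 °C; (CH2O)n, −78 °C → rt
Reagents that add atoms: trimethylaluminium, C[Al](C)C; formaldehyde (as paraformaldehyde), C=O
Why: Zirconium-catalysed carboalumination adds methyl and aluminium syn across the terminal alkyne with methyl on the internal carbon. The butyl ate complex is then hydroxymethylated with retention, so the E geometry of C4=C5 is fixed here and C6 enters as CH2OH.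

Step 8
Reactants: 15 (2E)-3-methyl-5-[(3R,4S)-3-(4-methylpent-3-en-1-yl)-3,4-dihydro-2H-pyran-4-yl]pent-2-en-1-ol
Product: 17 (3R,4S)-4-[(3E)-5-chloro-3-methylpent-3-en-1-yl]-3-(4-methylpent-3-en-1-yl)-3,4-dihydro-2H-pyran, via allylic mesylate 16 (not isolated)
Conditions: MsCl, LiCl, 2,4,6-collidine, DMF, 0 °C
Reagents that add atoms: lithium chloride, [Li+].[Cl-]
Why: Mesylation in the presence of chloride converts the primary allylic alcohol into the chloride by SN2 displacement without allylic transposition; the collidine buffer protects the enol ether.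

Step 9
Reactants: 17 (3R,4S)-4-[(3E)-5-chloro-3-methylpent-3-en-1-yl]-3-(4-methylpent-3-en-1-yl)-3,4-dihydro-2H-pyran
Product: 19 (3R,4S)-4-[(3E)-5-chloro-3-methylpent-3-en-1-yl]-3-(4-methylpent-3-en-1-yl)-3,4-dihydro-2H-pyran-5-carbaldehyde, via vinylogous iminium salt 18 (not isolated)
Conditions: POCl3, DMF, CH2Cl2, 0 °C → rt; then aq. NaOAc
Reagents that add atoms: N,N-dimethylformamide, CN(C)C=O; water, O
Why: Vilsmeier–Haack formylation: the chloroiminium ion attacks the nucleophilic β-carbon of the cyclic enol ether (C9), loss of the C9 proton gives the vinylogous iminium salt, and hydrolysis gives the β-alkoxyacrolein, as is known for dihydropyrans and glycals. This attaches C8; unactivated alkenes and the allylic chloride do not react.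

Step 10
Reactants: 19 (3R,4S)-4-[(3E)-5-chloro-3-methylpent-3-en-1-yl]-3-(4-methylpent-3-en-1-yl)-3,4-dihydro-2H-pyran-5-carbaldehyde; 20 methyl phenyl sulfone
Product: 22 1-[(3R,4S)-4-[(3E)-5-chloro-3-methylpent-3-en-1-yl]-3-(4-methylpent-3-en-1-yl)-3,4-dihydro-2H-pyran-5-yl]-2-(phenylsulfonyl)ethan-1-ol, via (phenylsulfonyl)methyllithium 21 (not isolated)
Conditions: 20, n-BuLi, THF, −78 °C; then 19, −78 °C; aq. NH4Cl
Reagents that add atoms: none
Why: 1,2-Addition of the α-sulfonyl carbanion to the aldehyde at −78 °C is much faster than its SN2 reaction with the allylic chloride, so one equivalent adds chemoselectively at C8 and brings in C7 with its activating group. The new carbinol centre (both epimers) is removed in step 11.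

Step 11
Reactants: 22 1-[(3R,4S)-4-[(3E)-5-chloro-3-methylpent-3-en-1-yl]-3-(4-methylpent-3-en-1-yl)-3,4-dihydro-2H-pyran-5-yl]-2-(phenylsulfonyl)ethan-1-ol
Product: 23 1-[(3R,4S)-4-[(3E)-5-chloro-3-methylpent-3-en-1-yl]-3-(4-methylpent-3-en-1-yl)-3,4-dihydro-2H-pyran-5-yl]-2-(phenylsulfonyl)ethan-1-one
Conditions: Dess–Martin periodinane, NaHCO3, CH2Cl2, 0 °C → rt
Reagents that add atoms: none
Why: Dess–Martin oxidation of the secondary β-hydroxy sulfone under bicarbonate buffer gives the β-keto sulfone without acid-induced ionisation of the alkoxy-allylic alcohol.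

Step 12
Reactants: 23 1-[(3R,4S)-4-[(3E)-5-chloro-3-methylpent-3-en-1-yl]-3-(4-methylpent-3-en-1-yl)-3,4-dihydro-2H-pyran-5-yl]-2-(phenylsulfonyl)ethan-1-one
Product: 24 (1S,4E,13R)-4-methyl-13-(4-methylpent-3-en-1-yl)-7-(phenylsulfonyl)-11-oxabicyclo[7.4.0]trideca-4,9-dien-8-one
Conditions: Cs2CO3, Bu4NI (cat.), MeCN, 2 mM (slow addition), 50 °C
Reagents that add atoms: none
Why: Intramolecular C-alkylation of the soft β-keto sulfone anion by the allylic halide (SN2, with iodide exchange in situ) under high dilution closes the C6–C7 bond. This type of closure is established for nine-membered carbocycles containing an (E)-trisubstituted alkene; SN2 displacement keeps the E geometry, and the dihydropyran holds the two chains on adjacent ring atoms. The C7 configuration is immaterial.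

Step 13
Reactants: 24 (1S,4E,13R)-4-methyl-13-(4-methylpent-3-en-1-yl)-7-(phenylsulfonyl)-11-oxabicyclo[7.4.0]trideca-4,9-dien-8-one
Product: 25 (1S,4E,13R)-4-methyl-13-(4-methylpent-3-en-1-yl)-11-oxabicyclo[7.4.0]trideca-4,9-dien-8-one
Conditions: SmI2, THF/MeOH, −78 °C
Reagents that add atoms: none
Why: Reductive desulfonylation: SmI2 cleaves the C–S bond α to the ketone by two single-electron transfers and methanol protonates the enolate; the vinylogous ester carbonyl is not reduced at this temperature.

Step 14
Reactants: 25 (1S,4E,13R)-4-methyl-13-(4-methylpent-3-en-1-yl)-11-oxabicyclo[7.4.0]trideca-4,9-dien-8-one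
Product: 27 (1S,4E,7E,13R)-4-methyl-13-(4-methylpent-3-en-1-yl)-11-oxabicyclo[7.4.0]trideca-4,7,9-trien-8-yl trifluoromethanesulfonate, via potassium dienolate 26 (not isolated)
Conditions: KN(SiMe3)2, THF, −78 °C; then PhNTf2, −78 → 0 °C
Reagents that add atoms: N-phenylbis(trifluoromethanesulfonimide), O=S(=O)(N(c1ccccc1)S(=O)(=O)C(F)(F)F)C(F)(F)F
Why: The vinylogous ester has α-hydrogens only at C7, so kinetic deprotonation is regiospecific and O-triflation of the dienolate gives the C7=C8 enol triflate. In a nine-membered ring that already holds an E alkene the new double bond can only be ring-cis, which is the geometry of the target.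

Step 15
Reactants: 27 (1S,4E,7E,13R)-4-methyl-13-(4-methylpent-3-en-1-yl)-11-oxabicyclo[7.4.0]trideca-4,7,9-trien-8-yl trifluoromethanesulfonate
Product: 28 (1S,4E,7E,13R)-4-methyl-13-(4-methylpent-3-en-1-yl)-11-oxabicyclo[7.4.0]trideca-4,7,9-triene-8-carbaldehyde
Conditions: Pd(PPh3)4 (5 mol%), LiCl, CO (1 atm), Bu3SnH (slow addition), THF, 50 °C
Reagents that add atoms: carbon monoxide, [C-]#[O+]
Why: Palladium-catalysed reductive carbonylation of an alkenyl triflate: oxidative addition to zerovalent palladium, CO insertion to the acyl complex and hydride transfer from the stannane give the enal with retention of the C7=C8 geometry. Slow addition of the stannane favours CO insertion over direct reduction.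

Step 16
Reactants: 28 (1S,4E,7E,13R)-4-methyl-13-(4-methylpent-3-en-1-yl)-11-oxabicyclo[7.4.0]trideca-4,7,9-triene-8-carbaldehyde
Product: 30 (2R)-2-[(1R,2S,3E,6E)-2,3-bis[(E)-(2,2-dimethylhydrazinylidene)methyl]-7-methylcyclonona-3,6-dien-1-yl]-6-methylhept-5-en-1-ol, via trans-fused lactol 29 (not isolated)
Conditions: 0.5 M aq. HCl, THF, 0 °C; Et3N to pH 9, rt; then AcOH/NaOAc (pH 5), Me2NNH2 (4 equiv), rt
Reagents that add atoms: 1,1-dimethylhydrazine, CN(C)N
Why: With the formyl group on C8 the C7 position is electron-poor, so the dienol ether is protonated at C9 and water opens the oxocarbenium ion to the lactol (enol ether hydrolysis). Mild base then lets C9 epimerise through the open hydroxy aldehyde towards the trans-fused lactol, in which the ring bonds at C1 and C9 are both equatorial on the pyran chair. Hydrazone formation at the enal and then at the lactol carbon pulls the ring open, frees the Ca hydroxyl and locks C9.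

Step 17
Reactants: 30 (2R)-2-[(1R,2S,3E,6E)-2,3-bis[(E)-(2,2-dimethylhydrazinylidene)methyl]-7-methylcyclonona-3,6-dien-1-yl]-6-methylhept-5-en-1-ol
Product: 31 (2R)-2-[(1R,2S,3E,6E)-2,3-bis[(E)-(2,2-dimethylhydrazinylidene)methyl]-7-methylcyclonona-3,6-dien-1-yl]-6-methylhept-5-en-1-yl acetate
Conditions: Ac2O, pyridine, DMAP (cat.), CH2Cl2, 0 °C → rt
Reagents that add atoms: acetic anhydride, CC(=O)OC(C)=O
Why: Nucleophile-catalysed O-acetylation of the only hydroxyl group; both aldehydes are masked, so no lactol acetate can form.

Step 18
Reactants: 31 (2R)-2-[(1R,2S,3E,6E)-2,3-bis[(E)-(2,2-dimethylhydrazinylidene)methyl]-7-methylcyclonona-3,6-dien-1-yl]-6-methylhept-5-en-1-yl acetate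
Product: 32 (2R)-2-[(1S,2S,3E,6E)-2,3-diformyl-7-methylcyclonona-3,6-dien-1-yl]-6-methylhept-5-en-1-yl acetate
Conditions: CuCl2 (4 equiv), THF/pH 7 phosphate buffer, rt
Reagents that add atoms: water, O
Why: Copper-assisted hydrolysis of N,N-dimethylhydrazones at neutral pH (the metal binds the liberated hydrazine) releases both aldehydes without the acid that would trigger a transannular carbonyl–ene reaction or the base that would epimerise C9.

## Compound list

1 | 5-(trimethylsilyl)pent-4-yn-1-ol | C[Si](C)(C)C#CCCCO | starting material
2 | 5-(trimethylsilyl)pent-4-ynal | C[Si](C)(C)C#CCCC=O | intermediate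
3 | (triphenylphosphoranylidene)acetaldehyde | O=CC=P(c1ccccc1)(c1ccccc1)c1ccccc1 | starting material
4 | (E)-7-(trimethylsilyl)hept-2-en-6-ynal | O=C/C=C/CCC#C[Si](C)(C)C | intermediate
5 | ethoxyacetylene | CCOC#C | starting material
6 | 5-bromo-2-methylpent-2-ene | CC(C)=CCCBr | starting material
7 | lithium ethoxyacetylide | CCOC#C[Li] | intermediate
8 | 1-ethoxy-6-methylhept-5-en-1-yne | CCOC#CCCC=C(C)C | intermediate
9 | (Z)-1-ethoxy-6-methylhepta-1,5-diene | CCO/C=C\CCC=C(C)C | intermediate
10 | (2S,3R,4R)-2-ethoxy-3-(4-methylpent-3-en-1-yl)-4-[4-(trimethylsilyl)but-3-yn-1-yl]-3,4-dihydro-2H-pyran (all-cis) | CCO[C@H]1OC=C[C@@H](CCC#C[Si](C)(C)C)[C@H]1CCC=C(C)C | intermediate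
11 | (3R,4S)-3-(4-methylpent-3-en-1-yl)-4-[4-(trimethylsilyl)but-3-yn-1-yl]-3,4-dihydro-2H-pyran | C1OC=C[C@@H](CCC#C[Si](C)(C)C)[C@H]1CCC=C(C)C | intermediate
12 | (3R,4S)-4-(but-3-yn-1-yl)-3-(4-methylpent-3-en-1-yl)-3,4-dihydro-2H-pyran | C1OC=C[C@@H](CCC#C)[C@H]1CCC=C(C)C | intermediate
13 | dimethyl{(1E)-2-methyl-4-[(3R,4S)-3-(4-methylpent-3-en-1-yl)-3,4-dihydro-2H-pyran-4-yl]but-1-en-1-yl}alane | C1OC=C[C@@H](CC/C(C)=C/[Al](C)C)[C@H]1CCC=C(C)C | intermediate
14 | lithium butyl(dimethyl){(1E)-2-methyl-4-[(3R,4S)-3-(4-methylpent-3-en-1-yl)-3,4-dihydro-2H-pyran-4-yl]but-1-en-1-yl}aluminate | C1OC=C[C@@H](CC/C(C)=C/[Al-](C)(C)CCCC)[C@H]1CCC=C(C)C.[Li+] | intermediate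
15 | (2E)-3-methyl-5-[(3R,4S)-3-(4-methylpent-3-en-1-yl)-3,4-dihydro-2H-pyran-4-yl]pent-2-en-1-ol | C1OC=C[C@@H](CC/C(C)=C/CO)[C@H]1CCC=C(C)C | intermediate
16 | (2E)-3-methyl-5-[(3R,4S)-3-(4-methylpent-3-en-1-yl)-3,4-dihydro-2H-pyran-4-yl]pent-2-en-1-yl methanesulfonate | C1OC=C[C@@H](CC/C(C)=C/COS(C)(=O)=O)[C@H]1CCC=C(C)C | intermediate
17 | (3R,4S)-4-[(3E)-5-chloro-3-methylpent-3-en-1-yl]-3-(4-methylpent-3-en-1-yl)-3,4-dihydro-2H-pyran | C1OC=C[C@@H](CC/C(C)=C/CCl)[C@H]1CCC=C(C)C | intermediate
18 | N-{[(3R,4S)-4-[(3E)-5-chloro-3-methylpent-3-en-1-yl]-3-(4-methylpent-3-en-1-yl)-3,4-dihydro-2H-pyran-5-yl]methylidene}-N-methylmethanaminium dichlorophosphate | C1OC=C(C=[N+](C)C)[C@@H](CC/C(C)=C/CCl)[C@H]1CCC=C(C)C.[O-]P(=O)(Cl)Cl | intermediate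
19 | (3R,4S)-4-[(3E)-5-chloro-3-methylpent-3-en-1-yl]-3-(4-methylpent-3-en-1-yl)-3,4-dihydro-2H-pyran-5-carbaldehyde | C1OC=C(C=O)[C@@H](CC/C(C)=C/CCl)[C@H]1CCC=C(C)C | intermediate
20 | methyl phenyl sulfone | CS(=O)(=O)c1ccccc1 | starting material
21 | (phenylsulfonyl)methyllithium | [Li]CS(=O)(=O)c1ccccc1 | intermediate
22 | 1-[(3R,4S)-4-[(3E)-5-chloro-3-methylpent-3-en-1-yl]-3-(4-methylpent-3-en-1-yl)-3,4-dihydro-2H-pyran-5-yl]-2-(phenylsulfonyl)ethan-1-ol (both carbinol epimers) | C1OC=C(C(O)CS(=O)(=O)c2ccccc2)[C@@H](CC/C(C)=C/CCl)[C@H]1CCC=C(C)C | intermediate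
23 | 1-[(3R,4S)-4-[(3E)-5-chloro-3-methylpent-3-en-1-yl]-3-(4-methylpent-3-en-1-yl)-3,4-dihydro-2H-pyran-5-yl]-2-(phenylsulfonyl)ethan-1-one | C1OC=C(C(=O)CS(=O)(=O)c2ccccc2)[C@@H](CC/C(C)=C/CCl)[C@H]1CCC=C(C)C | intermediate
24 | (1S,4E,13R)-4-methyl-13-(4-methylpent-3-en-1-yl)-7-(phenylsulfonyl)-11-oxabicyclo[7.4.0]trideca-4,9-dien-8-one (both C7 epimers; positions 1–9 are the ring carbons C1–C9 of the target, 10 the C9 formyl carbon, 12 Ca, 13 Cb) | C1OC=C2C(=O)C(S(=O)(=O)c3ccccc3)C/C=C(C)/CC[C@H]2[C@H]1CCC=C(C)C | intermediate
25 | (1S,4E,13R)-4-methyl-13-(4-methylpent-3-en-1-yl)-11-oxabicyclo[7.4.0]trideca-4,9-dien-8-one | C1OC=C2C(=O)CC/C=C(C)/CC[C@H]2[C@H]1CCC=C(C)C | intermediate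
26 | potassium (1S,4E,7E,13R)-4-methyl-13-(4-methylpent-3-en-1-yl)-11-oxabicyclo[7.4.0]trideca-4,7,9-trien-8-olate | C1OC=C2/C([O-])=C\C/C=C(C)/CC[C@H]2[C@H]1CCC=C(C)C.[K+] | intermediate
27 | (1S,4E,7E,13R)-4-methyl-13-(4-methylpent-3-en-1-yl)-11-oxabicyclo[7.4.0]trideca-4,7,9-trien-8-yl trifluoromethanesulfonate | C1OC=C2/C(OS(=O)(=O)C(F)(F)F)=C\C/C=C(C)/CC[C@H]2[C@H]1CCC=C(C)C | intermediate
28 | (1S,4E,7E,13R)-4-methyl-13-(4-methylpent-3-en-1-yl)-11-oxabicyclo[7.4.0]trideca-4,7,9-triene-8-carbaldehyde | C1OC=C2/C(C=O)=C\C/C=C(C)/CC[C@H]2[C@H]1CCC=C(C)C | intermediate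
29 | (1S,4E,7E,9S,13R)-10-hydroxy-4-methyl-13-(4-methylpent-3-en-1-yl)-11-oxabicyclo[7.4.0]trideca-4,7-diene-8-carbaldehyde (trans-fused; both anomers at C10) | OC1OC[C@H](CCC=C(C)C)[C@@H]2CC/C(C)=C/C/C=C(/C=O)[C@@H]12 | intermediate
30 | (2R)-2-[(1R,2S,3E,6E)-2,3-bis[(E)-(2,2-dimethylhydrazinylidene)methyl]-7-methylcyclonona-3,6-dien-1-yl]-6-methylhept-5-en-1-ol (the label 1R is the same spatial arrangement as 1S in 32) | OC[C@H](CCC=C(C)C)[C@@H]1CC/C(C)=C/C/C=C(/C=N/N(C)C)[C@H]1/C=N/N(C)C | intermediate
31 | (2R)-2-[(1R,2S,3E,6E)-2,3-bis[(E)-(2,2-dimethylhydrazinylidene)methyl]-7-methylcyclonona-3,6-dien-1-yl]-6-methylhept-5-en-1-yl acetate | CC(=O)OC[C@H](CCC=C(C)C)[C@@H]1CC/C(C)=C/C/C=C(/C=N/N(C)C)[C@H]1/C=N/N(C)C | intermediate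
32 | (2R)-2-[(1S,2S,3E,6E)-2,3-diformyl-7-methylcyclonona-3,6-dien-1-yl]-6-methylhept-5-en-1-yl acetate | CC(=O)OC[C@H](CCC=C(C)C)[C@@H]1CC/C(C)=C/C/C=C(/C=O)[C@H]1C=O | target

## Step count and least certain steps

Total: 18 steps. Longest linear sequence: 16 steps (steps 1, 2 and 5–18); steps 3 and 4 form the second branch.

Step 5 (key step). The β-substituent of the (Z)-enol ether may slow the cycloaddition so far that enal self-condensation takes over, or it may clash with the ligand and erode endo and facial selectivity. Fallback: stereocontrol by a covalently bound, recoverable auxiliary and activation by pressure instead of the chromium Lewis acid. The fallback sets out from 6 and 4 and comes back at 12. (1R,2S)-2-Phenylcyclohexanol is converted with KH and trichloroethylene into the dichlorovinyl ether F1. n-BuLi turns this into the lithium alkynyl ether F2, which is alkylated with 6 to give the ynol ether F3. Lindlar reduction gives the (Z)-enol ether F4. Cycloaddition of F4 with 4 at about 12 kbar (CH2Cl2, rt, no Lewis acid) gives the endo adducts, which are diastereomers and are separated by chromatography to provide the adduct F5; the antipode of the auxiliary is chosen for the better ratio. The conditions of step 6 then remove the auxiliary as its silyl ether and lead to 12.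

Step 6. The ring oxocarbenium ion may be captured by the trisubstituted alkene of the side chain (five-membered Prins closure) before hydride arrives. Fallback: the cation is trapped by a far better nucleophile and the C–H bond is then made by an anionic, not a cationic, pathway. It sets out from 10 and comes back at 11. PhSH with catalytic BF3·OEt2 at −78 °C exchanges ethoxy for phenylsulfanyl and gives the thioacetal F6. Reductive lithiation with lithium naphthalenide (LiC10H8, THF, −78 °C) gives the 2-lithio ether F7, which is protonated with MeOH to 11; K2CO3/MeOH then gives 12.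

Step 12. Intermolecular alkylation (dimers, oligomers) or O-alkylation may compete with closure of the strained ring. Fallback: the ring is closed at C8–C9 by a Nozaki–Hiyama–Kishi reaction, a method with a good record for nine-membered carbocycles. It sets out from 17 and comes back at 25. Alkylation of 17 with LiCH2CN (THF, −78 °C) gives the nitrile F8. Iodination of the enol ether β-carbon (N-iodosuccinimide, cat. AgNO3, MeCN) gives the iodide F9. iBu2AlH at −78 °C followed by mild aqueous work-up gives the aldehyde F10. CrCl2 with catalytic NiCl2 in DMSO/THF at high dilution gives the carbinol F11, and Dess–Martin oxidation gives 25.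

Step 15. Hydride may be transferred to the alkenylpalladium intermediate before CO insertion, which amounts to reduction of the triflate. Fallback: the carbon is introduced at the ester level, where no hydride donor is present, and the oxidation state is adjusted afterwards. It sets out from 27 and comes back at 28. Methoxycarbonylation (Pd(OAc)2, PPh3, CO, MeOH, Et3N, DMF) gives the methyl ester F12. iBu2AlH at −78 °C gives the allylic alcohol F13, and MnO2 gives 28.

Step 16. External protonation of C9 is expected to occur anti to the two cis substituents at C1 and Cb and so to give the cis-fused lactol first. The subsequent equilibration may then be incomplete, may favour the wrong epimer, or may be accompanied by migration of the C7=C8 bond. Fallback: C9 is fixed in the δ-lactone, where the C9 hydrogen is far more acidic and a weak base suffices. It sets out from 28 (hydrolysed and isolated as 29) and comes back at 29. Ag2CO3 on Celite in toluene oxidises the lactol to the lactone F14, which is equilibrated with Et3N to the trans-fused form. iBu2AlH at −78 °C reduces the lactone to the lactol and the enal to the allylic alcohol, giving the lactol alcohol F15. MnO2 restores the enal and returns 29 with C9 set, which continues with the hydrazine addition of step 16.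

## Further compounds

F1 | step 5 | (1R,2S)-1-{[(E)-1,2-dichloroethenyl]oxy}-2-phenylcyclohexane | Cl/C=C(/Cl)O[C@@H]1CCCC[C@H]1c1ccccc1
F2 | step 5 | lithium {[(1R,2S)-2-phenylcyclohexyl]oxy}acetylide | [Li]C#CO[C@@H]1CCCC[C@H]1c1ccccc1
F3 | step 5 | 6-methyl-1-{[(1R,2S)-2-phenylcyclohexyl]oxy}hept-5-en-1-yne | CC(C)=CCCC#CO[C@@H]1CCCC[C@H]1c1ccccc1
F4 | step 5 | (1Z)-6-methyl-1-{[(1R,2S)-2-phenylcyclohexyl]oxy}hepta-1,5-diene | CC(C)=CCC/C=C\O[C@@H]1CCCC[C@H]1c1ccccc1
F5 | step 5 | analogue of 10 with {[(1R,2S)-2-phenylcyclohexyl]oxy} in place of ethoxy (same all-cis arrangement at C2, C3 and C4) | O([C@H]1OC=C[C@@H](CCC#C[Si](C)(C)C)[C@H]1CCC=C(C)C)[C@@H]1CCCC[C@H]1c1ccccc1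
F6 | step 6 | analogue of 10 with phenylsulfanyl in place of ethoxy (both anomers) | c1ccccc1SC1OC=C[C@@H](CCC#C[Si](C)(C)C)[C@H]1CCC=C(C)C
F7 | step 6 | 2-lithio derivative of 11 (lithium at Ca) | [Li]C1OC=C[C@@H](CCC#C[Si](C)(C)C)[C@H]1CCC=C(C)C
F8 | step 12 | (4E)-5-methyl-7-[(3R,4S)-3-(4-methylpent-3-en-1-yl)-3,4-dihydro-2H-pyran-4-yl]hept-4-enenitrile | C1OC=C[C@@H](CC/C(C)=C/CCC#N)[C@H]1CCC=C(C)C
F9 | step 12 | (4E)-7-[(3R,4S)-5-iodo-3-(4-methylpent-3-en-1-yl)-3,4-dihydro-2H-pyran-4-yl]-5-methylhept-4-enenitrile | C1OC=C(I)[C@@H](CC/C(C)=C/CCC#N)[C@H]1CCC=C(C)C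
F10 | step 12 | (4E)-7-[(3R,4S)-5-iodo-3-(4-methylpent-3-en-1-yl)-3,4-dihydro-2H-pyran-4-yl]-5-methylhept-4-enal | C1OC=C(I)[C@@H](CC/C(C)=C/CCC=O)[C@H]1CCC=C(C)C
F11 | step 12 | (1S,4E,13R)-4-methyl-13-(4-methylpent-3-en-1-yl)-11-oxabicyclo[7.4.0]trideca-4,9-dien-8-ol (both C8 epimers) | C1OC=C2C(O)CC/C=C(C)/CC[C@H]2[C@H]1CCC=C(C)C
F12 | step 15 | methyl (1S,4E,7E,13R)-4-methyl-13-(4-methylpent-3-en-1-yl)-11-oxabicyclo[7.4.0]trideca-4,7,9-triene-8-carboxylate | C1OC=C2/C(C(=O)OC)=C\C/C=C(C)/CC[C@H]2[C@H]1CCC=C(C)C
F13 | step 15 | [(1S,4E,7E,13R)-4-methyl-13-(4-methylpent-3-en-1-yl)-11-oxabicyclo[7.4.0]trideca-4,7,9-trien-8-yl]methanol | C1OC=C2/C(CO)=C\C/C=C(C)/CC[C@H]2[C@H]1CCC=C(C)C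
F14 | step 16 | (1S,4E,7E,9S,13R)-4-methyl-13-(4-methylpent-3-en-1-yl)-10-oxo-11-oxabicyclo[7.4.0]trideca-4,7-diene-8-carbaldehyde | O=C1OC[C@H](CCC=C(C)C)[C@@H]2CC/C(C)=C/C/C=C(/C=O)[C@@H]12
F15 | step 16 | (1S,4E,7E,9S,13R)-8-(hydroxymethyl)-4-methyl-13-(4-methylpent-3-en-1-yl)-11-oxabicyclo[7.4.0]trideca-4,7-dien-10-ol (both anomers) | OC1OC[C@H](CCC=C(C)C)[C@@H]2CC/C(C)=C/C/C=C(/CO)[C@@H]12
A1 | alternative 1 | nine-membered dienyl carboxylic acid: C9 carboxyl, C8 CH2OTBS, Cb=Cc alkene, Ca p-methoxybenzyl ether | COc1ccc(COC/C(=C\CC=C(C)C)[C@@H]2CC/C(C)=C/C/C=C(/CO[Si](C)(C)C(C)(C)C)[C@H]2C(=O)O)cc1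
A2 | alternative 1 | thirteen-membered allylic lactone: ester oxygen on Cc, Cb=C1 alkene, C9 methylene α to the carbonyl | COc1ccc(COC/C2=C\CC/C(C)=C/C/C=C(/CO[Si](C)(C)C(C)(C)C)CC(=O)O[C@@H]2CC=C(C)C)cc1
A3 | alternative 2 | (E)-cyclononenone with C9 ketone, C1 and Cb in place, Ca TBS ether | CC(C)(C)[Si](C)(C)OC[C@H](CCC=C(C)C)[C@@H]1CC/C(C)=C/CCCC1=O
A4 | alternative 2 | cis-fused 7a-hydroxy-3a-methyloctahydroinden-4-yl 4-methylbenzenesulfonate carrying the side chain at C1 (C9 hydroxyl, C4 methyl and C5 tosylate on one face) | CC(C)(C)[Si](C)(C)OC[C@H](CCC=C(C)C)[C@@H]1CC[C@@]2(C)[C@H](OS(=O)(=O)c3ccc(C)cc3)CCC[C@@]12O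
A5 | alternative 3 | nine-membered dienone: C9 ketone, (E)-C4=C5, C8 CH2OTBS, Ca p-methoxybenzyl ether | COc1ccc(COC[C@H](CCC=C(C)C)[C@@H]2CC/C(C)=C/C/C=C(/CO[Si](C)(C)C(C)(C)C)C2=O)cc1
A6 | alternative 3 | trans-1,2-dialkenylcyclopent-2-en-1-ol: C9 carbinol with the C1(=C2H2) alkenyl group, C5 with the isopropenyl group, C8 CH2OTBS | COc1ccc(COC[C@H](CCC=C(C)C)C(=C)[C@@]2(O)[C@H](C(C)=C)CC=C2CO[Si](C)(C)C(C)(C)C)cc1
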